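The side chain is cut at C21–C22, the sp3–sp2 bond between the allylic CH2 and the vinylic CH of the sixth prenyl unit counted from the naphthoquinone ring. The key step reads the C20–C21 ethylene as a terminal 1,3-diene: 9-BBN hydroborates that one monosubstituted vinyl group among six alkenes, and the resulting homoallylic borane is joined in the same flask by B-alkyl Suzuki–Miyaura coupling to the (E)-iodoalkene C22–C32, made from (S)-citronellyl bromide by methylalumination. The diene partner carries the arene as its hydroquinone dimethyl ether and a C13 phenylsulfonyl group left from chain assembly; both are removed afterwards.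

Key step: step 13

Remark on the chemistry: the sulfonyl-bearing carbon C13 of compounds 24 to 26 forms as a mixture of both configurations and is written without a descriptor; it becomes CH2 in step 14. The only stereocentre of the target (27R) is bought with (S)-citronellyl bromide; no bond at it is ever broken, and the descriptor changes from S to R only because the CIP priorities change. Side-chain locants (C1 at the ring to C32) are those of the target throughout.

Step 1
Reactants: 1 (S)-citronellyl bromide; 2 trimethyl(prop-1-yn-1-yl)silane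
Product: 4 trimethyl[(6R)-6,10-dimethylundec-9-en-1-yn-1-yl]silane, via lithiated silylpropyne 3 (not isolated)
Conditions: n-BuLi, THF, −78 °C; then 1, DMPU, −78 °C → rt
Reagents that add atoms: none
Why: SN2 alkylation of the propargylic lithium reagent by the unhindered primary bromide should occur at its CH2 terminus (the silyl group disfavours the allenyl mode), adding C24, C23 and C22 without touching the stereocentre.

Step 2
Reactants: 4 trimethyl[(6R)-6,10-dimethylundec-9-en-1-yn-1-yl]silane
Product: 5 (6R)-6,10-dimethylundec-9-en-1-yne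
Conditions: K2CO3, MeOH, rt
Reagents that add atoms: none
Why: Methoxide-catalysed protodesilylation cleaves only the sp-carbon–silicon bond and leaves the trisubstituted alkene and the stereocentre alone.

Step 3
Reactants: 5 (6R)-6,10-dimethylundec-9-en-1-yne
Product: 7 (1E,6R)-1-iodo-2,6,10-trimethylundeca-1,9-diene, via alkenylalane 6 (not isolated)
Conditions: Me3Al, Cp2ZrCl2 (0.25 equiv), CH2Cl2, 0 °C → rt; then I2, THF, −30 °C → 0 °C
Reagents that add atoms: trimethylaluminium, C[Al](C)C; iodine, II
Why: Zirconium-catalysed methylalumination (Negishi carboalumination) adds Me and Al syn across the terminal alkyne with Al on the terminal carbon, and iodinolysis of the C–Al bond with retention fixes the (E)-2-methyl-1-iodoalkene while the isolated trisubstituted alkene stays inert.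

Step 4
Reactants: 8 menadione (2-methylnaphthalene-1,4-dione)
Product: 10 1,4-dimethoxy-2-methylnaphthalene, via menadiol 9 (not isolated)
Conditions: Na2S2O4, Bu4NBr (cat.), THF/H2O, rt; then aq. KOH, Me2SO4, rt
Reagents that add atoms: dimethyl sulfate, COS(=O)(=O)OC
Why: Dithionite reduction of the quinone followed in the same flask by phase-transfer Williamson O-methylation is a standard reductive methylation that masks the quinone against the organometallic and hydride steps.

Step 5
Reactants: 10 1,4-dimethoxy-2-methylnaphthalene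
Product: 11 2-bromo-1,4-dimethoxy-3-methylnaphthalene
Conditions: Br2, CH2Cl2, 0 °C
Reagents that add atoms: bromine, BrBr
Why: Electrophilic aromatic bromination should go to C3, the only free position of the electron-rich dimethoxylated ring.

Step 6
Reactants: 11 2-bromo-1,4-dimethoxy-3-methylnaphthalene; 12 (2E,6E)-farnesyl bromide
Product: 15 1,4-dimethoxy-2-methyl-3-[(2E,6E)-3,7,11-trimethyldodeca-2,6,10-trien-1-yl]naphthalene, via aryllithium 13 (not isolated), via lithium diarylcuprate 14 (not isolated)
Conditions: n-BuLi, THF, −78 °C; CuBr·SMe2 (0.5 equiv), −78 → −40 °C; then 12, −78 → 0 °C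
Reagents that add atoms: none
Why: Bromine–lithium exchange and transmetalation give a lithium diarylcuprate whose allylic substitution of the primary farnesyl bromide should take place at the α-carbon (SN2) with the (2E,6E) geometry kept, the γ-carbon being fully substituted.

Step 7
Reactants: 15 1,4-dimethoxy-2-methyl-3-[(2E,6E)-3,7,11-trimethyldodeca-2,6,10-trien-1-yl]naphthalene
Product: 16 (2E,6E,10E)-12-(1,4-dimethoxy-3-methylnaphthalen-2-yl)-2,6,10-trimethyldodeca-2,6,10-trien-1-ol
Conditions: SeO2 (0.3 equiv), t-BuOOH, salicylic acid (cat.), CH2Cl2, 0 °C → rt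
Reagents that add atoms: selenium dioxide, O=[Se]=O; tert-butyl hydroperoxide, CC(C)(C)OO
Why: Riley-type allylic oxidation (ene reaction of SeO2, then 2,3-sigmatropic shift) should favour the (E)-methyl group of the terminal isopropylidene unit, the most accessible trisubstituted alkene, and deliver the (E)-allylic alcohol.

Step 8
Reactants: 16 (2E,6E,10E)-12-(1,4-dimethoxy-3-methylnaphthalen-2-yl)-2,6,10-trimethyldodeca-2,6,10-trien-1-ol
Product: 17 2-[(2E,6E,10E)-12-bromo-3,7,11-trimethyldodeca-2,6,10-trien-1-yl]-1,4-dimethoxy-3-methylnaphthalene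
Conditions: CBr4, PPh3, CH2Cl2, −20 → 0 °C
Reagents that add atoms: carbon tetrabromide, BrC(Br)(Br)Br
Why: Appel bromination converts the primary allylic alcohol through an oxyphosphonium ion under neutral, cold conditions, which should avoid allylic transposition and keep the E geometry.

Step 9
Reactants: 18 geranyl bromide
Product: 19 {[(2E)-3,7-dimethylocta-2,6-dien-1-yl]sulfonyl}benzene (geranyl phenyl sulfone)
Conditions: PhSO2Na, DMF, rt
Reagents that add atoms: sodium benzenesulfinate, [Na+].[O-]S(=O)c1ccccc1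
Why: S-Alkylation of the sulfinate by the allylic bromide (SN2) in a dipolar aprotic solvent gives the sulfone that will acidify the future C13.

Step 10
Reactants: 19 geranyl phenyl sulfone
Product: 21 (2E,6E)-2,6-dimethyl-8-(phenylsulfonyl)octa-2,6-dienal, via hydroxy sulfone 20 (not isolated)
Conditions: SeO2 (0.3 equiv), t-BuOOH, salicylic acid (cat.), CH2Cl2, rt; then MnO2, CH2Cl2, rt
Reagents that add atoms: selenium dioxide, O=[Se]=O; tert-butyl hydroperoxide, CC(C)(C)OO
Why: Riley-type allylic oxidation is directed to the (E)-methyl group of the distal isopropylidene unit because the sulfonyl group deactivates the nearer alkene, and MnO2 then oxidises only the allylic alcohol, so that alcohol and any enal already present converge on the (E)-enal.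

Step 11
Reactants: 21 (2E,6E)-2,6-dimethyl-8-(phenylsulfonyl)octa-2,6-dienal
Product: 22 {[(2E,6E)-3,7-dimethylnona-2,6,8-trien-1-yl]sulfonyl}benzene
Conditions: Zn, CH2Br2, TiCl4, THF, 0 °C; then 21, CH2Cl2, rt
Reagents that add atoms: dibromomethane, BrCBr
Why: Lombardo–Takai methylenation with the non-basic gem-dizinc/titanium reagent converts the enal into the terminal diene without deprotonating the acidic allylic sulfone and without touching the E-alkenes.

Step 12
Reactants: 22 {[(2E,6E)-3,7-dimethylnona-2,6,8-trien-1-yl]sulfonyl}benzene; 17 2-[(2E,6E,10E)-12-bromo-3,7,11-trimethyldodeca-2,6,10-trien-1-yl]-1,4-dimethoxy-3-methylnaphthalene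
Product: 24 1,4-dimethoxy-2-methyl-3-[(2E,6E,10E,14E,18E)-3,7,11,15,19-pentamethyl-13-(phenylsulfonyl)henicosa-2,6,10,14,18,20-hexaen-1-yl]naphthalene, via lithiated sulfone 23 (not isolated)
Conditions: n-BuLi, THF/DMPU, −78 °C; then 17, −78 → −20 °C
Reagents that add atoms: none
Why: Alkylation of the sulfonyl-stabilised allylic carbanion at its α-carbon by the primary allylic bromide (Biellmann-type coupling, SN2) forms C12–C13 head to tail with all alkene geometries kept, and the new C13 centre forms unselectively and is erased later.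

Step 13
Reactants: 24 1,4-dimethoxy-2-methyl-3-[(2E,6E,10E,14E,18E)-3,7,11,15,19-pentamethyl-13-(phenylsulfonyl)henicosa-2,6,10,14,18,20-hexaen-1-yl]naphthalene; 7 (1E,6R)-1-iodo-2,6,10-trimethylundeca-1,9-diene
Product: 26 1,4-dimethoxy-2-methyl-3-[(2E,6E,10E,14E,18E,22E,27R)-3,7,11,15,19,23,27,31-octamethyl-13-(phenylsulfonyl)dotriaconta-2,6,10,14,18,22,30-heptaen-1-yl]naphthalene, via alkyl-9-BBN 25 (not isolated)
Conditions: 9-BBN (1.5 equiv), THF, 0 °C → rt; then H2O, Cs2CO3, 7, PdCl2(dppf) (5 mol %), AsPh3 (10 mol %), DMF, rt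
Reagents that add atoms: none
Why: 9-BBN adds H–B syn and anti-Markovnikov across the only monosubstituted alkene of 24 (C20=C21), placing boron on C21, while the five trisubstituted alkenes react far more slowly, so 25 should form as a single homoallylic borane. Zerovalent palladium generated from PdCl2(dppf) inserts into the C–I bond of 7 with retention, the carbonate-activated borate transfers its primary alkyl group to palladium, and reductive elimination forms C21–C22 with the (22E) geometry of the iodide carried over unchanged. The closest known reaction type is the one-pot diene hydroboration/B-alkyl Suzuki–Miyaura coupling with (E)-2-methyl-1-iodoalkenes. No ring is closed and no stereocentre is made; the (27R) centre of 7 is remote and untouched, and the C13 sulfonyl centre stays a mixture that step 14 erases. The step needs chemoselective hydroboration (secured by the single terminal vinyl group), suppression of β-hydride elimination from the alkylpalladium intermediate (secured by the wide-bite-angle dppf ligand with AsPh3) and survival of the allylic sulfone (oxidative addition to the iodoalkene at room temperature should far outrun ionisation of the sulfone).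

Step 14
Reactants: 26 1,4-dimethoxy-2-methyl-3-[(2E,6E,10E,14E,18E,22E,27R)-3,7,11,15,19,23,27,31-octamethyl-13-(phenylsulfonyl)dotriaconta-2,6,10,14,18,22,30-heptaen-1-yl]naphthalene
Product: 27 1,4-dimethoxy-2-methyl-3-[(2E,6E,10E,14E,18E,22E,27R)-3,7,11,15,19,23,27,31-octamethyldotriaconta-2,6,10,14,18,22,30-heptaen-1-yl]naphthalene
Conditions: PdCl2(dppp) (10 mol %), LiBHEt3, THF, 0 °C
Reagents that add atoms: none
Why: Zerovalent palladium ionises the allylic sulfone to a π-allyl complex and hydride from LiBHEt3 is delivered to the less substituted terminus C13, so the C14=C15 alkene should stay in place with E geometry (palladium-catalysed reductive desulfonylation).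

Step 15
Reactants: 27 1,4-dimethoxy-2-methyl-3-[(2E,6E,10E,14E,18E,22E,27R)-3,7,11,15,19,23,27,31-octamethyldotriaconta-2,6,10,14,18,22,30-heptaen-1-yl]naphthalene
Product: 28 2-methyl-3-[(2E,6E,10E,14E,18E,22E,27R)-3,7,11,15,19,23,27,31-octamethyldotriaconta-2,6,10,14,18,22,30-heptaen-1-yl]naphthalene-1,4-dione (CNP0319612.1)
Conditions: (NH4)2Ce(NO3)6, MeCN/CH2Cl2/H2O, 0 °C
Reagents that add atoms: water, O
Why: Two-electron oxidative demethylation of the 1,4-dimethoxyarene by tetravalent cerium (water attacks the arene radical cation, methanol is lost) should unmask the 1,4-naphthoquinone at 0 °C faster than the isolated alkenes are oxidised.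

Compound list
1 | (S)-citronellyl bromide, (6S)-8-bromo-2,6-dimethyloct-2-ene | CC(C)=CCC[C@H](C)CCBr | starting material
2 | trimethyl(prop-1-yn-1-yl)silane | CC#C[Si](C)(C)C | starting material
3 | (3-lithioprop-1-yn-1-yl)trimethylsilane | [Li]CC#C[Si](C)(C)C | intermediate
4 | trimethyl[(6R)-6,10-dimethylundec-9-en-1-yn-1-yl]silane | CC(C)=CCC[C@H](C)CCCC#C[Si](C)(C)C | intermediate
5 | (6R)-6,10-dimethylundec-9-en-1-yne | CC(C)=CCC[C@H](C)CCCC#C | intermediate
6 | dimethyl[(1E,6R)-2,6,10-trimethylundeca-1,9-dien-1-yl]alane | CC(C)=CCC[C@H](C)CCC/C(C)=C/[Al](C)C | intermediate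
7 | (1E,6R)-1-iodo-2,6,10-trimethylundeca-1,9-diene | CC(C)=CCC[C@H](C)CCC/C(C)=C/I | intermediate
8 | menadione, 2-methylnaphthalene-1,4-dione | CC1=CC(=O)c2ccccc2C1=O | starting material
9 | menadiol, 2-methylnaphthalene-1,4-diol | Cc1cc(O)c2ccccc2c1O | intermediate
10 | 1,4-dimethoxy-2-methylnaphthalene | COc1cc(C)c(OC)c2ccccc12 | intermediate
11 | 2-bromo-1,4-dimethoxy-3-methylnaphthalene | COc1c(Br)c(C)c(OC)c2ccccc12 | intermediate
12 | (2E,6E)-farnesyl bromide | CC(C)=CCC/C(C)=C/CC/C(C)=C/CBr | starting material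
13 | (1,4-dimethoxy-3-methylnaphthalen-2-yl)lithium | [Li]c1c(C)c(OC)c2ccccc2c1OC | intermediate
14 | lithium bis(1,4-dimethoxy-3-methylnaphthalen-2-yl)cuprate | [Li+].COc1c(C)c([Cu-]c2c(C)c(OC)c3ccccc3c2OC)c(OC)c2ccccc12 | intermediate
15 | 1,4-dimethoxy-2-methyl-3-[(2E,6E)-3,7,11-trimethyldodeca-2,6,10-trien-1-yl]naphthalene | CC(C)=CCC/C(C)=C/CC/C(C)=C/Cc1c(C)c(OC)c2ccccc2c1OC | intermediate
16 | (2E,6E,10E)-12-(1,4-dimethoxy-3-methylnaphthalen-2-yl)-2,6,10-trimethyldodeca-2,6,10-trien-1-ol | OC/C(C)=C/CC/C(C)=C/CC/C(C)=C/Cc1c(C)c(OC)c2ccccc2c1OC | intermediate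
17 | 2-[(2E,6E,10E)-12-bromo-3,7,11-trimethyldodeca-2,6,10-trien-1-yl]-1,4-dimethoxy-3-methylnaphthalene | BrC/C(C)=C/CC/C(C)=C/CC/C(C)=C/Cc1c(C)c(OC)c2ccccc2c1OC | intermediate
18 | geranyl bromide, (2E)-1-bromo-3,7-dimethylocta-2,6-diene | CC(C)=CCC/C(C)=C/CBr | starting material
19 | geranyl phenyl sulfone, {[(2E)-3,7-dimethylocta-2,6-dien-1-yl]sulfonyl}benzene | CC(C)=CCC/C(C)=C/CS(=O)(=O)c1ccccc1 | intermediate
20 | (2E,6E)-2,6-dimethyl-8-(phenylsulfonyl)octa-2,6-dien-1-ol | OC/C(C)=C/CC/C(C)=C/CS(=O)(=O)c1ccccc1 | intermediate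
21 | (2E,6E)-2,6-dimethyl-8-(phenylsulfonyl)octa-2,6-dienal | O=C/C(C)=C/CC/C(C)=C/CS(=O)(=O)c1ccccc1 | intermediate
22 | {[(2E,6E)-3,7-dimethylnona-2,6,8-trien-1-yl]sulfonyl}benzene | C=C/C(C)=C/CC/C(C)=C/CS(=O)(=O)c1ccccc1 | intermediate
23 | 1-lithio derivative of 22 (α-sulfonyl allylic carbanion) | C=C/C(C)=C/CC/C(C)=C/C([Li])S(=O)(=O)c1ccccc1 | intermediate
24 | 1,4-dimethoxy-2-methyl-3-[(2E,6E,10E,14E,18E)-3,7,11,15,19-pentamethyl-13-(phenylsulfonyl)henicosa-2,6,10,14,18,20-hexaen-1-yl]naphthalene (C13 epimers) | C=C/C(C)=C/CC/C(C)=C/C(C/C(C)=C/CC/C(C)=C/CC/C(C)=C/Cc1c(C)c(OC)c2ccccc2c1OC)S(=O)(=O)c1ccccc1 | intermediate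
25 | B-alkyl-9-borabicyclo[3.3.1]nonane from 24 (boron on C21) | C1CCC2CCCC1B2CC/C(C)=C/CC/C(C)=C/C(C/C(C)=C/CC/C(C)=C/CC/C(C)=C/Cc1c(C)c(OC)c2ccccc2c1OC)S(=O)(=O)c1ccccc1 | intermediate
26 | 1,4-dimethoxy-2-methyl-3-[(2E,6E,10E,14E,18E,22E,27R)-3,7,11,15,19,23,27,31-octamethyl-13-(phenylsulfonyl)dotriaconta-2,6,10,14,18,22,30-heptaen-1-yl]naphthalene (C13 epimers) | CC(C)=CCC[C@H](C)CCC/C(C)=C/CC/C(C)=C/CC/C(C)=C/C(C/C(C)=C/CC/C(C)=C/CC/C(C)=C/Cc1c(C)c(OC)c2ccccc2c1OC)S(=O)(=O)c1ccccc1 | intermediate
27 | 1,4-dimethoxy-2-methyl-3-[(2E,6E,10E,14E,18E,22E,27R)-3,7,11,15,19,23,27,31-octamethyldotriaconta-2,6,10,14,18,22,30-heptaen-1-yl]naphthalene | CC(C)=CCC[C@H](C)CCC/C(C)=C/CC/C(C)=C/CC/C(C)=C/CC/C(C)=C/CC/C(C)=C/CC/C(C)=C/Cc1c(C)c(OC)c2ccccc2c1OC | intermediate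
28 | 2-methyl-3-[(2E,6E,10E,14E,18E,22E,27R)-3,7,11,15,19,23,27,31-octamethyldotriaconta-2,6,10,14,18,22,30-heptaen-1-yl]naphthalene-1,4-dione (CNP0319612.1) | CC(C)=CCC[C@H](C)CCC/C(C)=C/CC/C(C)=C/CC/C(C)=C/CC/C(C)=C/CC/C(C)=C/CC/C(C)=C/CC1=C(C)C(=O)c2ccccc2C1=O | target

Total step count: 15.
Longest linear sequence: 9 steps (steps 4, 5, 6, 7, 8, 12, 13, 14, 15). The iodoalkene branch (steps 1 to 3) and the diene sulfone branch (steps 9 to 11) run in parallel.

Steps most likely to fail

1. Step 13 (key step). The alkylborane may transfer to palladium too slowly, so that β-hydride elimination and protodeboronation consume it, or zerovalent palladium may ionise the allylic sulfone. The fallback sets out from 24 and comes back at 27, bypassing 26 and step 14. Hydroboration of 24 with 9-BBN as before, followed by NaOH/H2O2, should give the primary alcohol (3E,7E,11E,15E,19E)-21-(1,4-dimethoxy-3-methylnaphthalen-2-yl)-3,7,11,15,19-pentamethyl-9-(phenylsulfonyl)henicosa-3,7,11,15,19-pentaen-1-ol F1. Reductive desulfonylation with PdCl2(dppp)/LiBHEt3, now with no diene present, should give the sulfone-free alcohol F2. I2, PPh3 and imidazole convert it to the primary iodide F3. Iodine–lithium exchange with t-BuLi (2 equiv, Et2O, −78 °C) gives the alkyllithium F4, and ZnBr2 the homoallylic alkylzinc bromide F5. Negishi coupling of F5 with 7 under Pd(PPh3)4 catalysis in THF at rt, the classical alkyl–alkenyl coupling for head-to-tail polyprenyl chains, should then give 27.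

2. Step 7. Site selectivity among three trisubstituted alkenes may be poor, and over-oxidation to the enal or attack at internal allylic positions may erode the material. The fallback sets out from 15 and comes back at 17, bypassing 16 and step 8. NBS in THF/H2O at 0 °C should form the terminal bromohydrin F6 selectively, since the chain coils in aqueous medium and exposes the terminal alkene. K2CO3 in MeOH closes it to the terminal epoxide F7. Al(OiPr)3 in refluxing toluene isomerises the epoxide to the secondary allylic alcohol with a 1,1-disubstituted alkene F8. PBr3 in Et2O at −10 °C should convert F8 with allylic transposition (SN2′) to the primary (E)-allylic bromide 17; any (Z)-isomer would be removed by chromatography.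

3. Step 14. The C14=C15 double bond may migrate or lose its E geometry through the π-allylpalladium intermediate, or hydride may be delivered to the wrong allyl terminus. The fallback sets out from 26 and comes back at 27: single-electron reductive cleavage of the C–S bond with sodium amalgam Na(Hg) and Na2HPO4 in MeOH/THF at −20 °C replaces the π-allylpalladium/hydride pathway by a radical-anion fragmentation followed by protonation of the allyl anion. This fallback makes no compound beyond the compound list (entry F0).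

Further compounds
F1 | step 13 | (3E,7E,11E,15E,19E)-21-(1,4-dimethoxy-3-methylnaphthalen-2-yl)-3,7,11,15,19-pentamethyl-9-(phenylsulfonyl)henicosa-3,7,11,15,19-pentaen-1-ol (C9 epimers) | OCC/C(C)=C/CC/C(C)=C/C(C/C(C)=C/CC/C(C)=C/CC/C(C)=C/Cc1c(C)c(OC)c2ccccc2c1OC)S(=O)(=O)c1ccccc1
F2 | step 13 | (3E,7E,11E,15E,19E)-21-(1,4-dimethoxy-3-methylnaphthalen-2-yl)-3,7,11,15,19-pentamethylhenicosa-3,7,11,15,19-pentaen-1-ol | OCC/C(C)=C/CC/C(C)=C/CC/C(C)=C/CC/C(C)=C/CC/C(C)=C/Cc1c(C)c(OC)c2ccccc2c1OC
F3 | step 13 | 2-[(2E,6E,10E,14E,18E)-21-iodo-3,7,11,15,19-pentamethylhenicosa-2,6,10,14,18-pentaen-1-yl]-1,4-dimethoxy-3-methylnaphthalene | ICC/C(C)=C/CC/C(C)=C/CC/C(C)=C/CC/C(C)=C/CC/C(C)=C/Cc1c(C)c(OC)c2ccccc2c1OC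
F4 | step 13 | 21-lithio analogue of F3 (primary alkyllithium) | [Li]CC/C(C)=C/CC/C(C)=C/CC/C(C)=C/CC/C(C)=C/CC/C(C)=C/Cc1c(C)c(OC)c2ccccc2c1OC
F5 | step 13 | 21-(bromozincio) analogue of F3 (homoallylic alkylzinc bromide) | Br[Zn]CC/C(C)=C/CC/C(C)=C/CC/C(C)=C/CC/C(C)=C/CC/C(C)=C/Cc1c(C)c(OC)c2ccccc2c1OC
F6 | step 7 | (6E,10E)-3-bromo-12-(1,4-dimethoxy-3-methylnaphthalen-2-yl)-2,6,10-trimethyldodeca-6,10-dien-2-ol (racemic) | CC(C)(O)C(Br)CC/C(C)=C/CC/C(C)=C/Cc1c(C)c(OC)c2ccccc2c1OC
F7 | step 7 | 2-[(2E,6E)-9-(3,3-dimethyloxiran-2-yl)-3,7-dimethylnona-2,6-dien-1-yl]-1,4-dimethoxy-3-methylnaphthalene (racemic) | CC1(C)OC1CC/C(C)=C/CC/C(C)=C/Cc1c(C)c(OC)c2ccccc2c1OC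
F8 | step 7 | (6E,10E)-12-(1,4-dimethoxy-3-methylnaphthalen-2-yl)-2,6,10-trimethyldodeca-1,6,10-trien-3-ol (racemic) | C=C(C)C(O)CC/C(C)=C/CC/C(C)=C/Cc1c(C)c(OC)c2ccccc2c1OC
F0 | step 14 | none | none
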